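1.90 min⁻¹ is the unfolding constant of free enzyme in delta at 57 °C, up from 0.00343 min⁻¹ at 37 °C, and the run lasts 3.0 min.

    substrate → uncatalysed product (k1 = 0.00257 min⁻¹, Ea1 = 109 kJ mol⁻¹)
    substrate + free enzyme → target + free enzyme, rate k2*[substrate]*[free enzyme]/(1 + ([substrate]/Km2)) (Km2 = 14.5 mM, k2 = 2.19 × 10⁵ L mol⁻¹ min⁻¹, Ea2 = 44.0 kJ mol⁻¹)
    free enzyme → unfolded enzyme (k3 = 0.00343 min⁻¹, Ea3 = 269 kJ mol⁻¹)
    target ⇌ isomer of the product (K4 = 16.9, k4 = 0.0988 min⁻¹, Ea4 = 82.0 kJ mol⁻¹, ΔH4 = −22.0 kJ mol⁻¹)
    (constants at 37 °C)

| setting | delta | theta | zeta | eta |
|---|---|---|---|---|
| substrate | 24 mM | 24 mM | 24 mM | 24 mM |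
| free enzyme | 2.4 µM | 2.4 µM | 2.4 µM | 2.4 µM |
| temperature | 57 °C | −3 °C | 37 °C | 17 °C |
| time | 3.0 min | 3.0 min | 3.0 min | 3.0 min |

1. the flask that comes out highest in amount of target, in percent of the substrate charged, or "all alike" when all lie within 1.5 percentage points (delta / theta / zeta / eta / all alike)
2. target at the end, in percent of the substrate charged, delta
3. target at the end, in percent of the substrate charged, theta
4. target at the end, in percent of the substrate charged, zeta
5. target at the end, in percent of the substrate charged, eta

- constants are those at 37 °C; use the activation energies and enthalpies for any other temperature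

I reckon each flask through the length of time its charge of free enzyme effectively works. Two extreme flasks can be solved in the head. If free enzyme never unfolded, that time would be the run, 3.0 min. If it unfolded quickly against the run, the time would be the inverse of the unfolding constant, 0.526 min at delta's temperature. With first-order unfolding, the working time of a real flask lies below both. Delta gives 0.523 min, close to the second extreme, and zeta gives 2.98 min, close to the first. This is the working time: the integral of the free fraction of the enzyme over the run, or the run length at full strength that does the same work. Free enzyme in eta unfolds more slowly than in zeta, and theta is colder still, so for eta and theta I take the run itself.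

Heat also speeds the catalysis. At the start, c(substrate) falls with a pseudo-first-order constant, the catalysed rate constant times c(free enzyme) divided by the saturation factor 2.66. That constant is 0.556 min⁻¹ in delta, 0.198 min⁻¹ in zeta, 0.0611 min⁻¹ in eta and 0.0158 min⁻¹ in theta. Conversion follows from the exponential of this constant times the working time, and that product is larger for zeta than for the others. I hold the constant fixed, which reads low as c(substrate) falls, and I ignore isomerisation during the working time, which reads high.

After the working time, target decays forward to isomer of the product at 0.678 min⁻¹ in delta. My figures are 4.71 % for delta, 4.64 % for theta, 44.5 % for zeta and 16.7 % for eta. The winner is zeta.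

The forecast also names zeta, with 6.6 % for delta, 4.7 % for theta, 43.7 % for zeta and 17.4 % for eta. Its grounds open: “The reaction is enzyme-limited, so I integrated the saturable law”. Its figure for delta stands above mine, and its figure for zeta stands below mine.

The simulation gives zeta highest, with 6.60 % in delta, 4.70 % in theta, 44.0 % in zeta and 17.4 % in eta. In delta, free enzyme stands at 5.75 % of its charge after 1.50 min, when 94.8 % of the working time is spent. A repeat of theta at 12 °C has a working time of 3.00 min and a constant of 0.0443 min⁻¹, so I reckon 12.4 % target there, and that flask holds 12.8 %.

(The rate constants stand for no real mixture; the rest is arithmetic.)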